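Numbering: ring A = C1 (diprenyl carbon), C2 (C=O), C3, C4, C5 (acyl-bearing), C6 (C=O); ring B = C3–C7H2–C8H–O9–C4, with the CMe2OH group on C8.
Cuts, in order: both C1–prenyl bonds (ring A becomes aromatic again), the two C–CH3 bonds of the carbinol (leaving a C8 ester), C7–C8 together with O9–C8, then C3–C7 and the C5–acyl bond, back to phloroglucinol.
Enabling feature: in ring B only C8 is bonded to both C7 and O9. It can therefore arrive as a one-carbon donor–acceptor unit (an ammonium ylide) spanning the termini of the heterodiene C7=C3–C4=O9 of an ortho-quinone methide of ring A. MOM ethers on the oxygens of C2 and C6 leave the ketone-chelated oxygen on C4 as the only possible O9.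
Forward order: ring A is bought. Acylation, double MOM protection, aminomethylation at C3 and quaternisation prepare the methide, and ring B closes in the (4+1) annulation. Ester-to-carbinol conversion and a dearomatising double prenylation at C1 finish the target.
Stereochemistry: the single stereocentre C8 (S) is set in the annulation by a cinchona-derived ammonium leaving group (SN2 closure with inversion) and is not touched afterwards.

Key step: step 7

Assumption: the alkaloid series is chosen to deliver (S)-C8; either pseudoenantiomer would be carried through steps 5 to 7 in the same way.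

Step 1
Reactants: 1 phloroglucinol; 2 2-methylpropanoyl chloride
Product: 3 1-(2,4,6-trihydroxyphenyl)-2-methylpropan-1-one
Conditions: AlCl3 (3.5 equiv), PhNO2, 65 °C; then aq HCl
Reagents that add atoms: none
Why: Friedel–Crafts C-acylation of the very electron-rich triol should stop after one acyl group because the chelated aryl ketone deactivates the ring.

Step 2
Reactants: 3 1-(2,4,6-trihydroxyphenyl)-2-methylpropan-1-one
Product: 4 1-[2-hydroxy-4,6-bis(methoxymethoxy)phenyl]-2-methylpropan-1-one
Conditions: MOMCl (2.3 equiv), iPr2NEt (3 equiv), CH2Cl2, 0 °C to rt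
Reagents that add atoms: chloromethyl methyl ether, COCCl
Why: In this Williamson-type O-alkylation two hydroxyls are etherified while the last one stays locked in a six-membered hydrogen bond to the ketone, the usual outcome for 2,4,6-trihydroxyaryl ketones, and this free oxygen is the future O9.

Step 3
Reactants: 4 1-[2-hydroxy-4,6-bis(methoxymethoxy)phenyl]-2-methylpropan-1-one
Product: 5 1-[3-(dimethylaminomethyl)-2-hydroxy-4,6-bis(methoxymethoxy)phenyl]-2-methylpropan-1-one
Conditions: dimethylmethyleneammonium iodide (1.1 equiv), Et3N (1.2 equiv), CH2Cl2, rt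
Reagents that add atoms: dimethylmethyleneammonium iodide, C=[N+](C)C.[I-]
Why: Mannich aminomethylation with a preformed iminium salt goes ortho to the free phenol, so C3 (between OH and one OMOM) should react rather than C1, which is crowded by two OMOM groups and has no neighbouring hydroxyl to guide the electrophile.

Step 4
Reactants: 5 1-[3-(dimethylaminomethyl)-2-hydroxy-4,6-bis(methoxymethoxy)phenyl]-2-methylpropan-1-one
Product: 6 [2-hydroxy-4,6-bis(methoxymethoxy)-3-(2-methylpropanoyl)phenyl]methyl-trimethylammonium iodide
Conditions: MeI (3 equiv), Et2O, rt, dark; salt filtered off and washed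
Reagents that add atoms: iodomethane, CI
Why: Menshutkin quaternisation of the benzylic tertiary amine is fast, the chelated phenol is not alkylated without base, and precipitation of the salt allows all excess MeI to be removed before the base-mediated step.

Step 5
Reactants: 7 quinidine or quinine
Product: 8 O-methylquinidine or O-methylquinine
Conditions: NaH (1.3 equiv), DMF, 0 °C to rt; then MeI (1.05 equiv), 0 °C
Reagents that add atoms: iodomethane, CI
Why: Williamson etherification of the C9 hydroxyl after full deprotonation outruns N-methylation, leaves all stereocentres untouched and removes a hydroxyl that could otherwise add to the methide in step 7.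

Step 6
Reactants: 8 O-methylquinidine or O-methylquinine; 9 tert-butyl bromoacetate
Product: 10 N-(2-tert-butoxy-2-oxoethyl)-O-methylquinidinium or -quininium bromide (quaternised at the quinuclidine nitrogen)
Conditions: THF, rt; salt filtered off
Reagents that add atoms: none
Why: In this Menshutkin reaction the quinuclidine nitrogen is far more nucleophilic than the quinoline nitrogen and the α-bromo ester is a very reactive SN2 partner, so a single ammonium salt should form.

Step 7
Reactants: 6 [2-hydroxy-4,6-bis(methoxymethoxy)-3-(2-methylpropanoyl)phenyl]methyl-trimethylammonium iodide; 10 N-(2-tert-butoxy-2-oxoethyl)-O-methylquinidinium or -quininium bromide, whichever leads to the (2S)-ester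
Product: 14 tert-butyl (2S)-4,6-bis(methoxymethoxy)-7-(2-methylpropanoyl)-2,3-dihydrobenzofuran-2-carboxylate, via ammonium ylide 11 (not isolated), via ortho-quinone methide 12 (not isolated), via (R)-betaine 13 (not isolated)
Conditions: 10 (1.5 equiv), Cs2CO3 (4 equiv), CH2Cl2, 0 °C to rt, 6 added in portions; 8 recovered by acid wash
Reagents that add atoms: none
Why: Cs2CO3 deprotonates the chelated C4 phenol of 6, which expels NMe3 to give methide 12, and deprotonates 10 to ylide 11; the ylide carbon adds to the unsubstituted terminus C7 (bond C7–C8, ring A rearomatises) and the phenoxide O9 of betaine 13 then displaces the quinuclidinium group from C8 (bond O9–C8). The closest known reaction type is the (4+1) annulation of ortho-quinone methides with ammonium, pyridinium or sulfonium ylides, which is established in enantioselective form with cinchona-derived ammonium ylides on substituted methides and in racemic form for unsubstituted methides released from Mannich-base methiodides. Ring B closes in a 5-exo-tet SN2 mode with inversion at C8. C8 is the only new stereocentre: its two betaine epimers interconvert through reversible deprotonation of the acidic α-ammonium ester position, and the chosen chiral quinuclidinium leaving group should let the (R)-epimer reach the anti O9···C8–N alignment more easily, so that this epimer closes faster and delivers (S)-14 under Curtin–Hammett control. The step needs chemoselective use of one oxygen, which the substrate secures because the oxygens on C2 and C6 are MOM ethers, so only O9 can build the methide and close the ring and no further acidic hydroxyl can turn the methide into an unreactive anion or a carbon nucleophile. The tert-butyl ester blocks the competing six-membered lactonisation of O9 onto the ester carbonyl, and portionwise addition of sparingly soluble 6 to excess ylide keeps the methide concentration low enough to suppress its dimerisation.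

Step 8
Reactants: 14 tert-butyl (2S)-4,6-bis(methoxymethoxy)-7-(2-methylpropanoyl)-2,3-dihydrobenzofuran-2-carboxylate
Product: 16 methyl (2S)-4,6-dihydroxy-7-(2-methylpropanoyl)-2,3-dihydrobenzofuran-2-carboxylate, via carboxylic acid 15 (not isolated)
Conditions: HCl (3 M in MeOH), 55 °C
Reagents that add atoms: methanol, CO
Why: Acid-catalysed acetal exchange frees both phenols, and the same medium cleaves the tert-butyl ester (AAL1) and re-esterifies acid 15 (Fischer esterification), so all partial products converge on the more reactive methyl ester, with no carbinol yet present to dehydrate and C8 safe because acid enolisation of an α-aryloxy ester is slow.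

Step 9
Reactants: 16 methyl (2S)-4,6-dihydroxy-7-(2-methylpropanoyl)-2,3-dihydrobenzofuran-2-carboxylate
Product: 18 1-[(2S)-4,6-dihydroxy-2-(2-hydroxypropan-2-yl)-2,3-dihydrobenzofuran-7-yl]-2-methylpropan-1-one, via methyl ketone 17 (not isolated)
Conditions: MeMgBr (6 equiv), THF, −20 °C to rt; then 1 M HCl, 0 °C
Reagents that add atoms: methylmagnesium bromide, C[Mg]Br
Why: In this double Grignard addition the first two equivalents make magnesium phenoxides ortho and para to the aryl ketone, which as a chelated, doubly vinylogous carboxylate flanked by two ortho substituents and an isopropyl group should resist attack, while the α-oxygenated methyl ester takes up two methyl groups fast enough to keep the configuration at C8.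

Step 10
Reactants: 18 1-[(2S)-4,6-dihydroxy-2-(2-hydroxypropan-2-yl)-2,3-dihydrobenzofuran-7-yl]-2-methylpropan-1-one; 19 1-bromo-3-methylbut-2-ene
Product: 21 garcinielliptone HD, via monoprenyl phenol 20 (not isolated)
Conditions: 19 (2.4 equiv), KOH (4 equiv), H2O/MeOH, 0 °C to rt; then 1 M HCl
Reagents that add atoms: none
Why: Alkylative dearomatisation of acylphloroglucinols in protic base favours carbon over oxygen, C1 is the only unsubstituted and most nucleophilic ring carbon (between two phenoxide oxygens), and the second prenylation at the same carbon gives a stabilised β-triketone enolate that should not react further, while C8 is remote and carries no acidic hydrogen.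

Compound list
1 | phloroglucinol (benzene-1,3,5-triol) | Oc1cc(O)cc(O)c1 | starting material
2 | 2-methylpropanoyl chloride | CC(C)C(Cl)=O | starting material
3 | 1-(2,4,6-trihydroxyphenyl)-2-methylpropan-1-one | CC(C)C(=O)c1c(O)cc(O)cc1O | intermediate
4 | 1-[2-hydroxy-4,6-bis(methoxymethoxy)phenyl]-2-methylpropan-1-one | CC(C)C(=O)c1c(O)cc(OCOC)cc1OCOC | intermediate
5 | 1-[3-(dimethylaminomethyl)-2-hydroxy-4,6-bis(methoxymethoxy)phenyl]-2-methylpropan-1-one | CC(C)C(=O)c1c(O)c(CN(C)C)c(OCOC)cc1OCOC | intermediate
6 | [2-hydroxy-4,6-bis(methoxymethoxy)-3-(2-methylpropanoyl)phenyl]methyl-trimethylammonium iodide | CC(C)C(=O)c1c(O)c(C[N+](C)(C)C)c(OCOC)cc1OCOC.[I-] | intermediate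
7 | quinidine or quinine (hand of the alkaloid not drawn here or below) | COC1=CC2=C(C=CN=C2C=C1)C(C3CC4CCN3CC4C=C)O | starting material
8 | O-methylquinidine or O-methylquinine | COC1=CC2=C(C=CN=C2C=C1)C(C3CC4CCN3CC4C=C)OC | intermediate
9 | tert-butyl bromoacetate | CC(C)(C)OC(=O)CBr | starting material
10 | N-(2-tert-butoxy-2-oxoethyl)-O-methylquinidinium or -quininium bromide | COC1=CC2=C(C=CN=C2C=C1)C(C3CC4CC[N+]3(CC(=O)OC(C)(C)C)CC4C=C)OC.[Br-] | intermediate
11 | ammonium ylide, 2-tert-butoxy-2-oxo-1-(O-methylquinidinium-1-yl or O-methylquininium-1-yl)ethan-1-ide | COC1=CC2=C(C=CN=C2C=C1)C(C3CC4CC[N+]3([CH-]C(=O)OC(C)(C)C)CC4C=C)OC | intermediate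
12 | ortho-quinone methide, 3,5-bis(methoxymethoxy)-6-methylidene-2-(2-methylpropanoyl)cyclohexa-2,4-dien-1-one | C=C1C(=O)C(C(=O)C(C)C)=C(OCOC)C=C1OCOC | intermediate
13 | (R)-betaine, 2-[(2R)-3-tert-butoxy-3-oxo-2-(O-methylquinidinium-1-yl or O-methylquininium-1-yl)propyl]-3,5-bis(methoxymethoxy)-6-(2-methylpropanoyl)phenolate | COC1=CC2=C(C=CN=C2C=C1)C(C3CC4CC[N+]3([C@@H](C(=O)OC(C)(C)C)Cc5c([O-])c(C(=O)C(C)C)c(OCOC)cc5OCOC)CC4C=C)OC | intermediate
14 | tert-butyl (2S)-4,6-bis(methoxymethoxy)-7-(2-methylpropanoyl)-2,3-dihydrobenzofuran-2-carboxylate | CC(C)C(=O)c1c(OCOC)cc(OCOC)c2c1O[C@H](C(=O)OC(C)(C)C)C2 | intermediate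
15 | (2S)-4,6-dihydroxy-7-(2-methylpropanoyl)-2,3-dihydrobenzofuran-2-carboxylic acid | CC(C)C(=O)c1c(O)cc(O)c2c1O[C@H](C(=O)O)C2 | intermediate
16 | methyl (2S)-4,6-dihydroxy-7-(2-methylpropanoyl)-2,3-dihydrobenzofuran-2-carboxylate | CC(C)C(=O)c1c(O)cc(O)c2c1O[C@H](C(=O)OC)C2 | intermediate
17 | 1-[(2S)-2-acetyl-4,6-dihydroxy-2,3-dihydrobenzofuran-7-yl]-2-methylpropan-1-one | CC(C)C(=O)c1c(O)cc(O)c2c1O[C@H](C(C)=O)C2 | intermediate
18 | 1-[(2S)-4,6-dihydroxy-2-(2-hydroxypropan-2-yl)-2,3-dihydrobenzofuran-7-yl]-2-methylpropan-1-one | CC(C)C(=O)c1c(O)cc(O)c2c1O[C@H](C(C)(C)O)C2 | intermediate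
19 | 1-bromo-3-methylbut-2-ene (prenyl bromide) | CC(C)=CCBr | starting material
20 | 1-[(2S)-4,6-dihydroxy-2-(2-hydroxypropan-2-yl)-5-(3-methylbut-2-enyl)-2,3-dihydrobenzofuran-7-yl]-2-methylpropan-1-one | CC(C)C(=O)c1c(O)c(CC=C(C)C)c(O)c2c1O[C@H](C(C)(C)O)C2 | intermediate
21 | garcinielliptone HD, (2S)-7-(1-hydroxy-2-methylpropylidene)-2-(2-hydroxypropan-2-yl)-5,5-bis(3-methylbut-2-enyl)-2,3-dihydrobenzofuran-4,6-dione | CC(C)=CCC1(CC=C(C)C)C(=O)C2=C(O[C@H](C(C)(C)O)C2)/C(=C(/O)C(C)C)C1=O | target

Total step count: 10. Longest linear sequence: 8 steps (1, 2, 3, 4, 7, 8, 9, 10); steps 5 and 6 form the short branch to the ammonium salt.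

Steps most likely to fail

**Step 7.**
- Risk: discrimination between the two rapidly interconverting betaine epimers may be weak in the ring closure, which would lower the enantiomeric purity at C8. Loss of NMe3 may also be sluggish, or the unsubstituted methide may condense with itself.
- Fallback: it sets out from 6 and returns at 18. It traps the methide with a four-carbon nucleophile and takes the stereochemistry from a catalyst-controlled epoxidation.
  - Treatment of 6 with 2-methylprop-1-enylmagnesium bromide (3 equiv, THF, −78 °C to 0 °C) should release the methide and add the alkenyl group to C7. This gives 1-[2-hydroxy-4,6-bis(methoxymethoxy)-3-(3-methylbut-2-enyl)phenyl]-2-methylpropan-1-one F1.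
  - Shi epoxidation (D-fructose-derived ketone catalyst, KHSO5 as the triple salt 2KHSO5·KHSO4·K2SO4, K2CO3 buffer, MeCN/H2O, 0 °C) should give 1-[3-{[(2R)-3,3-dimethyloxiran-2-yl]methyl}-2-hydroxy-4,6-bis(methoxymethoxy)phenyl]-2-methylpropan-1-one F2.
  - In the basic medium the neighbouring phenoxide opens F2 at C8 (5-exo-tet, inversion). This leads to 1-[(2S)-2-(2-hydroxypropan-2-yl)-4,6-bis(methoxymethoxy)-2,3-dihydrobenzofuran-7-yl]-2-methylpropan-1-one F3.
  - Mild acid (HCl, 0.5 M in MeOH, rt) then removes both MOM groups to reach 18.

**Step 10.**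
- Risk: O-prenylation may compete, the reaction may stop after the first prenylation, and the bromide may hydrolyse in the aqueous base.
- Fallback: it sets out from 18 and returns at 21. It replaces the SN2 alkylation by a reversible π-allyl transfer followed by olefin exchange.
  - Tsuji–Trost allylation with allyl methyl carbonate (2.5 equiv) and Pd(PPh3)4 in THF at 40 °C should funnel material to carbon, because O-allyl ethers re-ionise under zerovalent palladium catalysis. This gives (2S)-7-(1-hydroxy-2-methylpropylidene)-2-(2-hydroxypropan-2-yl)-5,5-di(prop-2-enyl)-2,3-dihydrobenzofuran-4,6-dione F4.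
  - Double cross-metathesis with excess 2-methylbut-2-ene (second-generation Grubbs catalyst, CH2Cl2, 40 °C) then converts both allyl groups into prenyl groups to give 21.

**Step 3.**
- Risk: aminomethylation may occur at C1, para to the free hydroxyl, or at both free ring positions.
- Fallback: it sets out from 4 and returns at 5. It delivers the C7 carbon within a metal phenoxide complex.
  - Casnati–Skattebøl ortho-formylation (MgCl2, Et3N, paraformaldehyde, MeCN, reflux) transfers formaldehyde only to the carbon next to the magnesium-bound oxygen. This should give 2-hydroxy-4,6-bis(methoxymethoxy)-3-(2-methylpropanoyl)benzaldehyde F5.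
  - Reductive amination (Me2NH, NaBH(OAc)3, 1,2-dichloroethane, rt) then leads to 5.

Further compounds
F1 | step 7 | 1-[2-hydroxy-4,6-bis(methoxymethoxy)-3-(3-methylbut-2-enyl)phenyl]-2-methylpropan-1-one | CC(C)C(=O)c1c(O)c(CC=C(C)C)c(OCOC)cc1OCOC
F2 | step 7 | 1-[3-{[(2R)-3,3-dimethyloxiran-2-yl]methyl}-2-hydroxy-4,6-bis(methoxymethoxy)phenyl]-2-methylpropan-1-one | CC(C)C(=O)c1c(O)c(C[C@H]2OC2(C)C)c(OCOC)cc1OCOC
F3 | step 7 | 1-[(2S)-2-(2-hydroxypropan-2-yl)-4,6-bis(methoxymethoxy)-2,3-dihydrobenzofuran-7-yl]-2-methylpropan-1-one | CC(C)C(=O)c1c(OCOC)cc(OCOC)c2c1O[C@H](C(C)(C)O)C2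
F4 | step 10 | (2S)-7-(1-hydroxy-2-methylpropylidene)-2-(2-hydroxypropan-2-yl)-5,5-di(prop-2-enyl)-2,3-dihydrobenzofuran-4,6-dione | C=CCC1(CC=C)C(=O)C2=C(O[C@H](C(C)(C)O)C2)/C(=C(/O)C(C)C)C1=O
F5 | step 3 | 2-hydroxy-4,6-bis(methoxymethoxy)-3-(2-methylpropanoyl)benzaldehyde | CC(C)C(=O)c1c(O)c(C=O)c(OCOC)cc1OCOC
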